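## Structural features

The target is an achiral 2-arylbenzofuran. It consists of ring A (benzo ring C3a–C4–C5–C6–C7–C7a), ring B (furan O1–C2–C3–C3a–C7a) and ring C (aryl C1'–C6', joined through C2–C1'). With no stereocentre, every problem is one of regiochemistry, crowding and functional-group tolerance.

Ring A is a phloroglucinol with oxygen on C4, C6 and C7a. C7 carries the quaternary carbon of a 1,1-dimethylallyl group wedged between O1 and the C6 hydroxyl, whereas the very nucleophilic C5 must stay C–H.

Ring C is 1',2',3',5'-substituted. A normal prenyl chain on C2' is squeezed between the C2–C1' bond and the C3' methoxy group, the C5' hydroxyl is para to that chain, and only one of the four oxygen functions is methylated.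

The fragile groups are:
- the vinyl group next to the C6 hydroxyl, which closes to a dihydrofuran under acid or halonium ions;
- the trisubstituted prenyl alkene, which is sensitive to acid, electrophiles and hydrogenation;
- the free triphenol, which is sensitive to air in base and to electrophiles at C3 and C5.

The real difficulty has two parts. Carbon must be attached to C7 and C3a of ring A but not to C5. Ring B must be closed between two ortho-crowded halves without conditions that the two alkenes cannot stand.

The key step exploits two features. O1 on C7a has only one open ortho carbon, C3a, because C7 is blocked by the quaternary carbon. The C3(H)=C2(aryl) edge of ring B is the enamine-level form of an aryl methyl ketone. A [3,3] shift tethered through O1 can therefore deliver C3 only to C3a.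

In one sentence: ring B is made by an acylation-triggered [3,3] exchange of the N–O1 bond for the C3–C3a bond in an O-aryl ketoxime ether. That sentence does not describe the usual alkyne coupling followed by closure at oxygen.

## Logic of the disconnections

**23 ⇒ 20.** The three free hydroxyls are traced back to O–Si bonds, and C5–H is traced back to C5–CO2Me.
- Reason: the ester is a deliberate blocking group. It closes the carbon para to O1 against a Claisen–Cope continuation, shields C5 and C3 from electrophiles, and singles out the oxygen that becomes O1.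
- Gain: every later regiochemical question on ring A has one answer.
- Demand: one basic, acid-free operation must remove three silyl groups, saponify a flanked ester and decarboxylate.

**20 ⇒ 16 (key).** C3–C3a and O1–C2 are cut, and O1–N and N=C2 are restored.
- Reason: both ring B bonds then come from one acyclic precursor, and the crowded C2–C1' bond is never made by coupling.
- Gain: a bicyclic heteroaromatic becomes two benzenes held by a C=N–O link.
- Demand: the shift must run without free acid and must find C3a only.

**16 ⇒ 15 + 8.** The C2=N bond is cut.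
- Reason: this is the convergent union, a condensation that releases water.
- Gain: rings A and C are separated completely.
- Demand: an ortho-substituted ketone must condense under catalysis too weak to touch the alkenes.

**15 ⇒ 14.** The O1–N bond is cut.
- Reason: the phenol that the preceding step liberates is exactly O1.
- Gain: no aryl halide or boronate is needed.
- Demand: a small electrophilic NH2 donor must reach a phenoxide that stands next to a quaternary carbon.

**14 ⇒ 12.** The bond from C7 to the quaternary carbon is cut, and O1–CH2 is restored (aromatic Claisen retron).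
- Reason: O1 serves twice as a pivot, first for the C7 substituent and then for C3.
- Gain: 12 is symmetric, so the two ortho carbons are the same and the para carbon is blocked.
- Demand: the shift must proceed next to a silyloxy group, and the product must not react further at that temperature.

**12 ⇒ 11 ⇒ 9 + 10.** Two O–Si bonds are cut, then the O1–CH2 bond.
- Reason: in 9 only the future O1 is free of chelation to the ester.
- Gain: both pieces are commercial, and no statistical step falls on ring A.
- Demand: O-alkylation must win over C-alkylation, which calls for neutral conditions.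

**8 ⇒ 7 ⇒ 5.** The C3'O–CH3 bond is cut, then the C2'–CH2 bond with return of the allyl unit to the C3' oxygen (Claisen retron).
- Reason: the oxygen that ends as methoxy first delivers the prenyl chain, so the four oxygens are told apart without further tactics.
- Gain: a tetrasubstituted ring becomes a 1,3,5-trisubstituted one.
- Demand: migration must go to C2' and not to C4'.

**5 ⇒ 4 ⇒ 2 + 3 ⇒ 1.** The alkene is traced back to the alkyne, the O–C(CH3)2 bond is cut, then the O–Si bond.
- Reason: tertiary allyl aryl ethers are best reached through the propargyl ether.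
- Gain: the starting materials are commercial.
- Demand: one statistical monosilylation of a symmetric diol.

## Other disconnections considered

**Alternative 1** (the first that comes to mind): cut C3–C3a as an sp–sp2 bond and O1–C2 as the closure at the heteroatom. The forward plan has two stages.
- Sonogashira coupling of the iodophenol A1 (from 14) with the arylacetylene A2 (from 8) would give the o-alkynylphenol A3.
- A 5-endo-dig cyclisation at O1 would then give 20.

The chosen plan is preferred for three reasons.
- A1 needs an electrophilic iodine source while the O1–H/vinyl pair is set up for 5-exo iodoetherification.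
- A2 costs two further operations on 8.
- The coupling must take place at an iodide flanked on both sides, with an alkyne that is itself flanked by the prenyl chain.

From the same two compounds 14 and 8, the chosen plan needs three operations and no transition metal.

**Alternative 2:** cut C2=C3. The forward plan is an intramolecular Wittig reaction of the acyloxybenzylphosphonium salt A4, which also closes ring B at carbon. It is the nearest rival, but it has four drawbacks.
- It needs one extra carbon on C3a, which costs three operations on 14.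
- The phosphonium salt must be formed under hydrobromic acid conditions, which endanger both alkenes and pass through an o-quinone-methide-prone benzylic position.
- Ring C must be supplied at the acid level as A5 instead of as ketone 8.
- The hindered O1 must be acylated by a 2,6-flanked acyl donor.

The route would be longer, and its acidic stage is the wrong match for this substrate.

**Alternative 3:** cut both allyl–arene bonds (C7–quaternary carbon and C2'–CH2) at the same time. The forward plan is a twin sigmatropic shift of the bis(prenyl ether) A6 on a simple 2-arylbenzofuran core. It would need an ortho-Claisen from the C6 oxygen to C7 and a Claisen–Cope sequence from the C5' oxygen to C2'. It is attractive on paper, but the mechanism speaks against it.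
- The C6 ether can choose C5 as well as C7.
- On ring C both ortho carbons (C4', C6') carry hydrogen, so the first dienone should enolise before the Cope step.
- Four constitutional outcomes are open, and nothing in A6 selects one of them.
- The four oxygens would still have to be differentiated beforehand.

Key step: step 11

Remark: the C=N bond of 16 is drawn E, but either geometry leads to the same enamide 17. Compounds 6, 13 and 19 are racemic transients whose sp3 centres disappear.

## Route

Step 1
Reactants: 1 3,5-dihydroxyacetophenone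
Product: 2 1-[3-hydroxy-5-(triisopropylsilyloxy)phenyl]ethanone
Conditions: TIPSCl (1.0 equiv), imidazole, DMF, 0 °C to rt
Reagents that add atoms: triisopropylsilyl chloride, CC(C)[Si](Cl)(C(C)C)C(C)C
Why: Statistical monosilylation of a symmetric resorcinol; unreacted 1 and the bis-ether are easily separated and recycled. The TIPS ether should survive DBU, carbonate and heat, and it falls to hydroxide in the last step.

Step 2
Reactants: 2 1-[3-hydroxy-5-(triisopropylsilyloxy)phenyl]ethanone; 3 3-chloro-3-methylbut-1-yne
Product: 4 1-[3-(2-methylbut-3-yn-2-yloxy)-5-(triisopropylsilyloxy)phenyl]ethanone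
Conditions: CuCl2·2H2O (cat.), DBU, MeCN, 0 °C
Reagents that add atoms: none
Why: Copper-catalysed O-alkylation of a phenol with a tertiary propargylic chloride is the standard entry to aryl 1,1-dimethylpropargyl ethers. The low temperature keeps the ether from rearranging to a chromene.

Step 3
Reactants: 4 1-[3-(2-methylbut-3-yn-2-yloxy)-5-(triisopropylsilyloxy)phenyl]ethanone
Product: 5 1-[3-(2-methylbut-3-en-2-yloxy)-5-(triisopropylsilyloxy)phenyl]ethanone
Conditions: H2 (1 atm), Pd/CaCO3 poisoned with Pb(OAc)2 (Lindlar catalyst), quinoline, EtOAc, rt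
Reagents that add atoms: none
Why: Lindlar semihydrogenation should stop a terminal alkyne at the vinyl stage. The ketone and the aryl silyl ether are inert.

Step 4
Reactants: 5 1-[3-(2-methylbut-3-en-2-yloxy)-5-(triisopropylsilyloxy)phenyl]ethanone
Product: 7 1-[3-hydroxy-2-(3-methylbut-2-enyl)-5-(triisopropylsilyloxy)phenyl]ethanone, via ortho-dienone 6 (not isolated)
Conditions: o-xylene, 135 °C, Ar
Reagents that add atoms: none
Why: Aromatic Claisen rearrangement, accelerated by the gem-dimethyl group; the carbon that bonds to the ring is an unhindered CH2 terminus, so the flanked C2' is accessible. The known meta-substituent effects reinforce each other: the acetyl acceptor steers migration to the ortho carbon next to itself, and the silyloxy donor steers it to the carbon para to itself, both of which are C2'. Enolisation of 6 restores the arene.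

Step 5
Reactants: 7 1-[3-hydroxy-2-(3-methylbut-2-enyl)-5-(triisopropylsilyloxy)phenyl]ethanone
Product: 8 1-[3-methoxy-2-(3-methylbut-2-enyl)-5-(triisopropylsilyloxy)phenyl]ethanone
Conditions: MeI, K2CO3, acetone, rt
Reagents that add atoms: iodomethane, CI
Why: Williamson methylation of the only free phenol. Carbonate is too weak to enolise the ketone, and the TIPS ether resists silyl scrambling.

Step 6
Reactants: 9 methyl 2,4,6-trihydroxybenzoate; 10 3-methylbut-2-en-1-ol
Product: 11 methyl 2,6-dihydroxy-4-(3-methylbut-2-enyloxy)benzoate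
Conditions: PPh3, DIAD, THF, 0 °C to rt
Reagents that add atoms: none
Why: Mitsunobu etherification picks the most acidic, non-chelated 4-hydroxyl (the future O1); the 2- and 6-hydroxyls are tied to the ester by hydrogen bonds. The neutral medium avoids the C-prenylation that phloroglucinol phenoxides show with prenyl halides.

Step 7
Reactants: 11 methyl 2,6-dihydroxy-4-(3-methylbut-2-enyloxy)benzoate
Product: 12 methyl 2,6-bis(tert-butyldimethylsilyloxy)-4-(3-methylbut-2-enyloxy)benzoate
Conditions: TBSOTf (2.3 equiv), 2,6-lutidine, CH2Cl2, 0 °C to rt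
Reagents that add atoms: tert-butyldimethylsilyl triflate, CC(C)(C)[Si](C)(C)OS(=O)(=O)C(F)(F)F
Why: The silyl triflate/lutidine pair silylates chelated phenols that resist the chloride. TBS is chosen over TIPS to limit crowding beside the ester and the coming quaternary carbon.

Step 8
Reactants: 12 methyl 2,6-bis(tert-butyldimethylsilyloxy)-4-(3-methylbut-2-enyloxy)benzoate
Product: 14 methyl 2,6-bis(tert-butyldimethylsilyloxy)-4-hydroxy-3-(2-methylbut-3-en-2-yl)benzoate, via ortho-dienone 13 (not isolated)
Conditions: PhNEt2, 180 °C, Ar, sealed tube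
Reagents that add atoms: none
Why: Aromatic Claisen rearrangement of an aryl prenyl ether with allyl inversion sets the quaternary carbon on the future C7; the two ortho carbons are equivalent by symmetry. A Cope continuation to the para carbon would end at a quaternary, ester-bearing dienone that cannot aromatise and can only revert. The amine solvent speeds enolisation of 13 and keeps the medium free of acid.

Step 9
Reactants: 14 methyl 2,6-bis(tert-butyldimethylsilyloxy)-4-hydroxy-3-(2-methylbut-3-en-2-yl)benzoate
Product: 15 methyl 4-(aminooxy)-2,6-bis(tert-butyldimethylsilyloxy)-3-(2-methylbut-3-en-2-yl)benzoate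
Conditions: NaH, DMF, 0 °C; then O-(2,4-dinitrophenyl)hydroxylamine, 0 °C to rt; used at once
Reagents that add atoms: O-(2,4-dinitrophenyl)hydroxylamine, NOc1ccc(cc1[N+](=O)[O-])[N+](=O)[O-]
Why: Electrophilic amination of a phenoxide (substitution at nitrogen with a stabilised aryloxide as leaving group) is a known route to aryloxyamines. The transferred NH2 is small enough for the hindered O1, and the para ester tempers the ring so that the N–O bond of 15 should be stable enough to handle.

Step 10
Reactants: 15 methyl 4-(aminooxy)-2,6-bis(tert-butyldimethylsilyloxy)-3-(2-methylbut-3-en-2-yl)benzoate; 8 1-[3-methoxy-2-(3-methylbut-2-enyl)-5-(triisopropylsilyloxy)phenyl]ethanone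
Product: 16 methyl 2,6-bis(tert-butyldimethylsilyloxy)-4-[({(E)-1-[3-methoxy-2-(3-methylbut-2-enyl)-5-(triisopropylsilyloxy)phenyl]ethylidene}amino)oxy]-3-(2-methylbut-3-en-2-yl)benzoate
Conditions: PPTS (cat.), 4 Å MS, CH2Cl2–EtOH, 40 °C
Reagents that add atoms: none
Why: Oxime ether condensation of an alpha-effect nitrogen nucleophile with a ketone, drawn to completion by the sieves. PPTS is too weak an acid to protonate either alkene.

Step 11
Reactants: 16 methyl 2,6-bis(tert-butyldimethylsilyloxy)-4-[({(E)-1-[3-methoxy-2-(3-methylbut-2-enyl)-5-(triisopropylsilyloxy)phenyl]ethylidene}amino)oxy]-3-(2-methylbut-3-en-2-yl)benzoate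
Product: 20 methyl 4,6-bis(tert-butyldimethylsilyloxy)-2-[3-methoxy-2-(3-methylbut-2-enyl)-5-(triisopropylsilyloxy)phenyl]-7-(2-methylbut-3-en-2-yl)-1-benzofuran-5-carboxylate, via N-aryloxy enamide 17 (not isolated), via o-hydroxybenzyl N-acyl ketimine 18 (not isolated), via 2-amido-2,3-dihydrobenzofuran 19 (not isolated)
Conditions: CF3C(O)OTf (1.5 equiv), DMAP (3 equiv), CH2Cl2, 0 °C to rt
Reagents that add atoms: trifluoroacetyl triflate, O=C(OS(=O)(=O)C(F)(F)F)C(F)(F)F (its CF3CO group is carried only by 17, 18 and 19 and leaves again; no atom of it remains in 20)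
Why: The N-trifluoroacetyl-DMAP salt acylates the oxime nitrogen of 16, and DMAP removes a proton from the only enolisable position, the future C3 methyl group, to give enamide 17, whose weak N–O bond should let the [3,3] shift run at or below room temperature. The shift breaks N–O1 and forms C3–C3a through a six-membered transition state whose two bond-forming termini are unhindered (a CH2 terminus and a C–H carbon), and rearomatisation gives 18. Ring B then closes by 5-exo-trig addition of O1–H to the activated C2=N bond (19), and base-assisted loss of trifluoroacetamide aromatises it to 20, so C3–C3a and O1–C2 are both set in one flask. The closest known reaction type is the oxygen analogue of the Fischer indole synthesis in its acylation-triggered form, which is established for O-aryl oxime ethers of aryl methyl ketones as a route to 2-arylbenzofurans. Site selectivity rests on the substrate: of the two carbons ortho to O1, C7 bears the quaternary carbon, so a shift there would give a dienone that cannot aromatise and can only revert, and C5 lies outside the six-membered array and is blocked anyway. No stereocentre survives, since C2 of 19 forms racemic and becomes sp2 in 20. Chemoselectivity follows from the absence of free acid (triflic acid is held as its DMAP salt), halonium ion and transition metal, so both alkenes, the silyl ethers and the ester should persist, and the C5 ester lowers the tendency of C3 to be trifluoroacetylated.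

Step 12
Reactants: 20 methyl 4,6-bis(tert-butyldimethylsilyloxy)-2-[3-methoxy-2-(3-methylbut-2-enyl)-5-(triisopropylsilyloxy)phenyl]-7-(2-methylbut-3-en-2-yl)-1-benzofuran-5-carboxylate
Product: 23 2-[5-hydroxy-3-methoxy-2-(3-methylbut-2-enyl)phenyl]-7-(2-methylbut-3-en-2-yl)-1-benzofuran-4,6-diol (target), via triol methyl ester 21 (not isolated), via 5-carboxylic acid 22 (not isolated)
Conditions: KOH (excess), MeOH–H2O (4:1), degassed, reflux, Ar; then cold 1 M HCl to pH 5, 40 °C
Reagents that add atoms: water, O (its oxygen enters intermediate 22 only; 23 keeps nothing but hydrogen from it)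
Why: Aryl silyl ethers are cleaved by hot hydroxide. The ester, now flanked by two phenoxides, is saponified, and the resulting 2,6-dihydroxybenzoic acid loses CO2 by ipso-protonation, the same saponification–decarboxylation used to remove ester blocking groups from resorcinols. Base leaves both alkenes, the aryl methyl ether and the benzofuran untouched.

## Compound list

1 | 3,5-dihydroxyacetophenone | CC(=O)c1cc(O)cc(O)c1 | starting material
2 | 1-[3-hydroxy-5-(triisopropylsilyloxy)phenyl]ethanone | CC(=O)c1cc(O)cc(O[Si](C(C)C)(C(C)C)C(C)C)c1 | intermediate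
3 | 3-chloro-3-methylbut-1-yne | C#CC(C)(C)Cl | starting material
4 | 1-[3-(2-methylbut-3-yn-2-yloxy)-5-(triisopropylsilyloxy)phenyl]ethanone | CC(=O)c1cc(OC(C)(C)C#C)cc(O[Si](C(C)C)(C(C)C)C(C)C)c1 | intermediate
5 | 1-[3-(2-methylbut-3-en-2-yloxy)-5-(triisopropylsilyloxy)phenyl]ethanone | CC(=O)c1cc(OC(C)(C)C=C)cc(O[Si](C(C)C)(C(C)C)C(C)C)c1 | intermediate
6 | 5-acetyl-6-(3-methylbut-2-enyl)-3-(triisopropylsilyloxy)cyclohexa-2,4-dien-1-one (racemic, not isolated) | CC(=O)C1=CC(O[Si](C(C)C)(C(C)C)C(C)C)=CC(=O)C1CC=C(C)C | intermediate
7 | 1-[3-hydroxy-2-(3-methylbut-2-enyl)-5-(triisopropylsilyloxy)phenyl]ethanone | CC(=O)c1cc(O[Si](C(C)C)(C(C)C)C(C)C)cc(O)c1CC=C(C)C | intermediate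
8 | 1-[3-methoxy-2-(3-methylbut-2-enyl)-5-(triisopropylsilyloxy)phenyl]ethanone | CC(=O)c1cc(O[Si](C(C)C)(C(C)C)C(C)C)cc(OC)c1CC=C(C)C | intermediate
9 | methyl 2,4,6-trihydroxybenzoate | COC(=O)c1c(O)cc(O)cc1O | starting material
10 | 3-methylbut-2-en-1-ol | CC(C)=CCO | starting material
11 | methyl 2,6-dihydroxy-4-(3-methylbut-2-enyloxy)benzoate | COC(=O)c1c(O)cc(OCC=C(C)C)cc1O | intermediate
12 | methyl 2,6-bis(tert-butyldimethylsilyloxy)-4-(3-methylbut-2-enyloxy)benzoate | COC(=O)c1c(O[Si](C)(C)C(C)(C)C)cc(OCC=C(C)C)cc1O[Si](C)(C)C(C)(C)C | intermediate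
13 | methyl 2,6-bis(tert-butyldimethylsilyloxy)-3-(2-methylbut-3-en-2-yl)-4-oxocyclohexa-1,5-diene-1-carboxylate (racemic, not isolated) | C=CC(C)(C)C1C(=O)C=C(O[Si](C)(C)C(C)(C)C)C(C(=O)OC)=C1O[Si](C)(C)C(C)(C)C | intermediate
14 | methyl 2,6-bis(tert-butyldimethylsilyloxy)-4-hydroxy-3-(2-methylbut-3-en-2-yl)benzoate | C=CC(C)(C)c1c(O)cc(O[Si](C)(C)C(C)(C)C)c(C(=O)OC)c1O[Si](C)(C)C(C)(C)C | intermediate
15 | methyl 4-(aminooxy)-2,6-bis(tert-butyldimethylsilyloxy)-3-(2-methylbut-3-en-2-yl)benzoate | C=CC(C)(C)c1c(ON)cc(O[Si](C)(C)C(C)(C)C)c(C(=O)OC)c1O[Si](C)(C)C(C)(C)C | intermediate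
16 | methyl 2,6-bis(tert-butyldimethylsilyloxy)-4-[({(E)-1-[3-methoxy-2-(3-methylbut-2-enyl)-5-(triisopropylsilyloxy)phenyl]ethylidene}amino)oxy]-3-(2-methylbut-3-en-2-yl)benzoate | C/C(=N\Oc1cc(O[Si](C)(C)C(C)(C)C)c(C(=O)OC)c(O[Si](C)(C)C(C)(C)C)c1C(C)(C)C=C)c1cc(O[Si](C(C)C)(C(C)C)C(C)C)cc(OC)c1CC=C(C)C | intermediate
17 | N-aryloxy-N-(1-arylvinyl)trifluoroacetamide derived from 16 (not isolated) | C=C(N(Oc1cc(O[Si](C)(C)C(C)(C)C)c(C(=O)OC)c(O[Si](C)(C)C(C)(C)C)c1C(C)(C)C=C)C(=O)C(F)(F)F)c1cc(O[Si](C(C)C)(C(C)C)C(C)C)cc(OC)c1CC=C(C)C | intermediate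
18 | o-hydroxybenzyl aryl N-(trifluoroacetyl)ketimine, the rearomatised product of the [3,3] shift (not isolated) | C=CC(C)(C)c1c(O)c(CC(=NC(=O)C(F)(F)F)c2cc(O[Si](C(C)C)(C(C)C)C(C)C)cc(OC)c2CC=C(C)C)c(O[Si](C)(C)C(C)(C)C)c(C(=O)OC)c1O[Si](C)(C)C(C)(C)C | intermediate
19 | 2-aryl-2-(trifluoroacetamido)-2,3-dihydrobenzofuran (racemic, not isolated) | C=CC(C)(C)c1c(O[Si](C)(C)C(C)(C)C)c(C(=O)OC)c(O[Si](C)(C)C(C)(C)C)c2c1OC(NC(=O)C(F)(F)F)(c1cc(O[Si](C(C)C)(C(C)C)C(C)C)cc(OC)c1CC=C(C)C)C2 | intermediate
20 | methyl 4,6-bis(tert-butyldimethylsilyloxy)-2-[3-methoxy-2-(3-methylbut-2-enyl)-5-(triisopropylsilyloxy)phenyl]-7-(2-methylbut-3-en-2-yl)-1-benzofuran-5-carboxylate | C=CC(C)(C)c1c(O[Si](C)(C)C(C)(C)C)c(C(=O)OC)c(O[Si](C)(C)C(C)(C)C)c2cc(-c3cc(O[Si](C(C)C)(C(C)C)C(C)C)cc(OC)c3CC=C(C)C)oc12 | intermediate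
21 | methyl 4,6-dihydroxy-2-[5-hydroxy-3-methoxy-2-(3-methylbut-2-enyl)phenyl]-7-(2-methylbut-3-en-2-yl)-1-benzofuran-5-carboxylate (not isolated) | C=CC(C)(C)c1c(O)c(C(=O)OC)c(O)c2cc(-c3cc(O)cc(OC)c3CC=C(C)C)oc12 | intermediate
22 | 4,6-dihydroxy-2-[5-hydroxy-3-methoxy-2-(3-methylbut-2-enyl)phenyl]-7-(2-methylbut-3-en-2-yl)-1-benzofuran-5-carboxylic acid (not isolated) | C=CC(C)(C)c1c(O)c(C(=O)O)c(O)c2cc(-c3cc(O)cc(OC)c3CC=C(C)C)oc12 | intermediate
23 | 2-[5-hydroxy-3-methoxy-2-(3-methylbut-2-enyl)phenyl]-7-(2-methylbut-3-en-2-yl)-1-benzofuran-4,6-diol | C=CC(C)(C)c1c(O)cc(O)c2cc(-c3cc(O)cc(OC)c3CC=C(C)C)oc12 | target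

## Step count and least certain steps

Total step count: 12. Longest linear sequence: 8 (steps 1–5, then 10–12). The ring A branch (steps 6–9) adds 4 steps and joins at step 10.

**Step 11 (key step).**
- Risk: N-acylation at the crowded oxime nitrogen may be slow, so that enamide formation lags. The excess acylating agent could then attack C3 of the product already formed, or the sequence could stall before trifluoroacetamide is lost.
- Fallback (from 14 and 8, back at 20): the C3–C3a bond is made by cross-coupling instead of a sigmatropic shift.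
  - 14 is brominated at its only remaining ring C–H (NBS, cat. i-Pr2NH, CH2Cl2, −20 °C). This gives methyl 3-bromo-2,6-bis(tert-butyldimethylsilyloxy)-4-hydroxy-5-(2-methylbut-3-en-2-yl)benzoate F1.
  - The enolate of 8 is joined to F1 by ketone alpha-arylation under zerovalent palladium catalysis (Pd2(dba)3, XPhos, K3PO4, toluene, 90 °C). This gives the o-hydroxybenzyl aryl ketone F2, the oxygen counterpart of 18.
  - PPTS in warm toluene cyclodehydrates F2 to 20.

**Step 9.**
- Risk: the stabilised, hindered phenoxide may react slowly at nitrogen. Attack at the aromatic carbon of the aminating reagent (aryl transfer instead of amino transfer) and slow decay of the N–O compound on standing could then compete.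
- Fallback (from 14, back at 15): the polarity is reversed, so that C7a becomes the electrophile and the oxygen comes with the nitrogen.
  - 14 is converted with Tf2O and pyridine into the aryl triflate F3.
  - F3 is coupled with ethyl N-hydroxyacetimidate by palladium-catalysed C–O coupling ([(allyl)PdCl]2, t-BuBrettPhos, Cs2CO3, toluene, 65 °C). This gives the ethyl N-aryloxyacetimidate F4.
  - Cold aqueous HCl in 1,4-dioxane hydrolyses F4 to 15.

**Step 8.**
- Risk: compression between the migrating tertiary carbon and the buttressed silyloxy group may slow the shift. Loss of isoprene from the ether could then compete at the temperature needed. So could follow-up reactions of the product: a 1,5-hydrogen shift of the abnormal Claisen type, or ring closure of O1–H onto the vinyl group.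
- Fallback (from 11, back at 16): the shift is moved to the unsilylated stage, and silicon is introduced only after the union.
  - 11 is rearranged in aqueous ethanol in a sealed tube at 130 °C. The flanking group is then a small hydroxyl, and the protic medium accelerates the shift. The product is methyl 2,4,6-trihydroxy-3-(2-methylbut-3-en-2-yl)benzoate F5.
  - One equivalent of NaH followed by O-(2,4-dinitrophenyl)hydroxylamine aminates the most acidic, non-chelated 4-hydroxyl. This gives the aminooxy diol F6.
  - Condensation of F6 with 8 as in step 10 gives the oxime ether diol F7.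
  - TBSOTf and 2,6-lutidine convert F7 into 16.

**Step 4.**
- Risk: site selectivity between C2' and C4' may be incomplete, and thermal loss of isoprene from the tertiary ether may compete.
- Fallback (from 2, back at 8): the C2'–CH2 bond is made by cooperative directed ortho-metalation.
  - 2 is methylated (MeI, K2CO3) to 1-[3-methoxy-5-(triisopropylsilyloxy)phenyl]ethanone F8.
  - F8 is ketalised (ethylene glycol, PPTS, toluene, water separator) to the dioxolane F9.
  - F9 is lithiated with n-BuLi in THF at 0 °C at the carbon between the methoxy and ketal groups, and the aryllithium is alkylated with prenyl bromide in the presence of CuI. This gives the prenylated dioxolane F10.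
  - PPTS in aqueous acetone releases 8 from F10.

**Step 12.**
- Risk: saponification of an ester flanked by two phenoxides may be slow, and the polyphenolate may degrade oxidatively during a long reflux in base.
- Fallback (from 20, back at 23): the ester is opened at the alkyl–oxygen bond instead of the acyl–oxygen bond.
  - TBAF buffered with AcOH in THF at 0 °C gives 21, now isolated.
  - LiI in pyridine at reflux removes the ester methyl group by substitution at carbon.
  - The salt of 22 loses CO2 on mild acidification and gives 23.
  - This fallback makes no compound outside the compound list (F0).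

## Further compounds

F1 | step 11 | methyl 3-bromo-2,6-bis(tert-butyldimethylsilyloxy)-4-hydroxy-5-(2-methylbut-3-en-2-yl)benzoate | C=CC(C)(C)c1c(O)c(Br)c(O[Si](C)(C)C(C)(C)C)c(C(=O)OC)c1O[Si](C)(C)C(C)(C)C
F2 | step 11 | methyl 2,6-bis(tert-butyldimethylsilyloxy)-4-hydroxy-3-{2-[3-methoxy-2-(3-methylbut-2-enyl)-5-(triisopropylsilyloxy)phenyl]-2-oxoethyl}-5-(2-methylbut-3-en-2-yl)benzoate | C=CC(C)(C)c1c(O)c(CC(=O)c2cc(O[Si](C(C)C)(C(C)C)C(C)C)cc(OC)c2CC=C(C)C)c(O[Si](C)(C)C(C)(C)C)c(C(=O)OC)c1O[Si](C)(C)C(C)(C)C
F3 | step 9 | methyl 2,6-bis(tert-butyldimethylsilyloxy)-3-(2-methylbut-3-en-2-yl)-4-(trifluoromethylsulfonyloxy)benzoate | C=CC(C)(C)c1c(OS(=O)(=O)C(F)(F)F)cc(O[Si](C)(C)C(C)(C)C)c(C(=O)OC)c1O[Si](C)(C)C(C)(C)C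
F4 | step 9 | methyl 2,6-bis(tert-butyldimethylsilyloxy)-4-{[(E)-(1-ethoxyethylidene)amino]oxy}-3-(2-methylbut-3-en-2-yl)benzoate | CCO/C(C)=N/Oc1cc(O[Si](C)(C)C(C)(C)C)c(C(=O)OC)c(O[Si](C)(C)C(C)(C)C)c1C(C)(C)C=C
F5 | step 8 | methyl 2,4,6-trihydroxy-3-(2-methylbut-3-en-2-yl)benzoate | C=CC(C)(C)c1c(O)cc(O)c(C(=O)OC)c1O
F6 | step 8 | methyl 4-(aminooxy)-2,6-dihydroxy-3-(2-methylbut-3-en-2-yl)benzoate | C=CC(C)(C)c1c(ON)cc(O)c(C(=O)OC)c1O
F7 | step 8 | methyl 2,6-dihydroxy-4-[({(E)-1-[3-methoxy-2-(3-methylbut-2-enyl)-5-(triisopropylsilyloxy)phenyl]ethylidene}amino)oxy]-3-(2-methylbut-3-en-2-yl)benzoate | C/C(=N\Oc1cc(O)c(C(=O)OC)c(O)c1C(C)(C)C=C)c1cc(O[Si](C(C)C)(C(C)C)C(C)C)cc(OC)c1CC=C(C)C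
F8 | step 4 | 1-[3-methoxy-5-(triisopropylsilyloxy)phenyl]ethanone | CC(=O)c1cc(OC)cc(O[Si](C(C)C)(C(C)C)C(C)C)c1
F9 | step 4 | 2-[3-methoxy-5-(triisopropylsilyloxy)phenyl]-2-methyl-1,3-dioxolane | CC1(OCCO1)c1cc(OC)cc(O[Si](C(C)C)(C(C)C)C(C)C)c1
F10 | step 4 | 2-[3-methoxy-2-(3-methylbut-2-enyl)-5-(triisopropylsilyloxy)phenyl]-2-methyl-1,3-dioxolane | CC1(OCCO1)c1cc(O[Si](C(C)C)(C(C)C)C(C)C)cc(OC)c1CC=C(C)C
F0 | step 12 | none | none
A1 | alternative 1 | methyl 2,6-bis(tert-butyldimethylsilyloxy)-4-hydroxy-3-iodo-5-(2-methylbut-3-en-2-yl)benzoate | C=CC(C)(C)c1c(O)c(I)c(O[Si](C)(C)C(C)(C)C)c(C(=O)OC)c1O[Si](C)(C)C(C)(C)C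
A2 | alternative 1 | [3-ethynyl-5-methoxy-4-(3-methylbut-2-enyl)phenoxy]triisopropylsilane | C#Cc1cc(O[Si](C(C)C)(C(C)C)C(C)C)cc(OC)c1CC=C(C)C
A3 | alternative 1 | methyl 2,6-bis(tert-butyldimethylsilyloxy)-4-hydroxy-3-{[3-methoxy-2-(3-methylbut-2-enyl)-5-(triisopropylsilyloxy)phenyl]ethynyl}-5-(2-methylbut-3-en-2-yl)benzoate | C=CC(C)(C)c1c(O)c(C#Cc2cc(O[Si](C(C)C)(C(C)C)C(C)C)cc(OC)c2CC=C(C)C)c(O[Si](C)(C)C(C)(C)C)c(C(=O)OC)c1O[Si](C)(C)C(C)(C)C
A4 | alternative 2 | {2-[3-methoxy-2-(3-methylbut-2-enyl)-5-(triisopropylsilyloxy)benzoyloxy]-4,6-bis(tert-butyldimethylsilyloxy)-5-(methoxycarbonyl)-3-(2-methylbut-3-en-2-yl)benzyl}triphenylphosphonium bromide | C=CC(C)(C)c1c(OC(=O)c2cc(O[Si](C(C)C)(C(C)C)C(C)C)cc(OC)c2CC=C(C)C)c(C[P+](c2ccccc2)(c2ccccc2)c2ccccc2)c(O[Si](C)(C)C(C)(C)C)c(C(=O)OC)c1O[Si](C)(C)C(C)(C)C.[Br-]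
A5 | alternative 2 | 3-methoxy-2-(3-methylbut-2-enyl)-5-(triisopropylsilyloxy)benzoic acid | OC(=O)c1cc(O[Si](C(C)C)(C(C)C)C(C)C)cc(OC)c1CC=C(C)C
A6 | alternative 3 | 4-(tert-butyldimethylsilyloxy)-2-[3-methoxy-5-(3-methylbut-2-enyloxy)phenyl]-6-(3-methylbut-2-enyloxy)-1-benzofuran | CC(C)=CCOc1cc(O[Si](C)(C)C(C)(C)C)c2cc(-c3cc(OC)cc(OCC=C(C)C)c3)oc2c1
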